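**Retrosynthetic overview**
1. Feature: ring A is the carbocycle C1–C6 (C1 methoxy carbon, C2, C3 ketone, C4, C5, C6 carbinol). In it the C3 ketone stands directly beside the C4–C5 oxirane (ring B). This ring-embedded α,β-epoxy ketone is the retron of a Darzens condensation.
2. Key disconnection: C4–C5 and C4–O are cut together. This opens both rings to the acyclic (E)-β-methoxy enone 17 (C5 aldehyde, C6 OTBS, C4 as CCl2). In the forward sense ring A closes first (aldol) and ring B second (chloride displacement), in one flask.
3. Reshaped precursor: C6–H of the aldehyde is more acidic than an α-chloro ketone C–H. The C4 chloro enolate is therefore made by two-electron reduction of a C4 gem-dichloride, not with base. The extra chlorine is the activating group and also removes the C4 stereocentre from the precursor.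
4. Precursor assembly: 17 comes from ynone 13 by methanol oxa-Michael addition, selective primary desilylation and oxidation. 13 is split at C2–C3 into alkyne 5 (C5, C6, C1, C2; from glycerate ester 1) and dichloro aldehyde 10 (C3, C4, side chain; from 6 and 7).
5. Stereochemistry: C6 comes from 1, C5 is set from C6 in the aldol event, and C4 follows from the stereospecific oxirane closure. The acetonide is exchanged for silyl ethers before any enone exists, and desilylation ends the route.

Key step: step 11

Remark: the SMILES is read as 4R,5R,6S in the ring numbering above, with the epoxide oxygen and the C6 hydroxyl on the same face. C1–C6 in the text always mean these future ring atoms, whereas locants inside systematic names follow chain numbering.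

**Step 1**
Reactants: 1 methyl (S)-2,2-dimethyl-1,3-dioxolane-4-carboxylate
Product: 3 (R)-4-ethynyl-2,2-dimethyl-1,3-dioxolane, via (S)-glyceraldehyde acetonide 2 (not isolated)
Conditions: i-Bu2AlH, CH2Cl2, −78 °C; then MeOH, K2CO3, dimethyl (1-diazo-2-oxopropyl)phosphonate, −78 °C → rt
Reagents that add atoms: dimethyl (1-diazo-2-oxopropyl)phosphonate (Ohira–Bestmann reagent), CC(=O)C(=[N+]=[N-])P(=O)(OC)OC
Why: Partial reduction of the ester and Ohira–Bestmann (Seyferth–Gilbert type) homologation of the released aldehyde in the same flask is an established ester-to-alkyne conversion, and the future C6 stereocentre, taken from 1, is kept because aldehyde 2 is consumed as fast as it is set free.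

**Step 2**
Reactants: 3 (R)-4-ethynyl-2,2-dimethyl-1,3-dioxolane
Product: 4 (R)-but-3-yne-1,2-diol
Conditions: Dowex 50WX8 (H+ form), MeOH, rt
Reagents that add atoms: none
Why: Acid-catalysed transketalisation with methanol removes the acetonide now, while the molecule holds no enone, because a free C6 hydroxyl standing cis to the C3 ketone at a later stage would cyclodehydrate to a furan.

**Step 3**
Reactants: 4 (R)-but-3-yne-1,2-diol
Product: 5 (R)-3,4-bis(tert-butyldimethylsilyloxy)but-1-yne
Conditions: TBSCl (2.5 equiv), imidazole, DMF, rt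
Reagents that add atoms: tert-butyldimethylsilyl chloride (TBSCl), CC(C)(C)[Si](C)(C)Cl
Why: Imidazole-promoted silylation caps both hydroxyls in one operation, which keeps the C6 oxygen blocked until the last step and leaves the less hindered primary C5 silyl ether as the one that can be taken off selectively.

**Step 4**
Reactants: 6 methyl dichloroacetate; 7 (2E,6E)-farnesyl bromide
Product: 9 methyl (4E,8E)-2,2-dichloro-5,9,13-trimethyltetradeca-4,8,12-trienoate, via lithium dichloroacetate enolate 8 (not isolated)
Conditions: 6, LiN(SiMe3)2, THF, −78 °C; then 7, DMPU, −78 → −40 °C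
Reagents that add atoms: none
Why: Enolate alkylation of an α,α-dichloro ester with a primary allylic bromide proceeds by direct SN2 displacement, so both E alkenes are retained and C3, C4 and the two chlorines arrive in one piece.

**Step 5**
Reactants: 9 methyl (4E,8E)-2,2-dichloro-5,9,13-trimethyltetradeca-4,8,12-trienoate
Product: 10 (4E,8E)-2,2-dichloro-5,9,13-trimethyltetradeca-4,8,12-trienal
Conditions: i-Bu2AlH (1.05 equiv), CH2Cl2, −78 °C; aqueous potassium sodium tartrate
Reagents that add atoms: none
Why: Low-temperature partial reduction of an ester with i-Bu2AlH stops at the aldehyde because the two chlorines stabilise the tetrahedral aluminium hemiacetal until it is hydrolysed in the work-up.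

**Step 6**
Reactants: 5 (R)-3,4-bis(tert-butyldimethylsilyloxy)but-1-yne; 10 (4E,8E)-2,2-dichloro-5,9,13-trimethyltetradeca-4,8,12-trienal
Product: 12 (2R,8E,12E)-1,2-bis(tert-butyldimethylsilyloxy)-6,6-dichloro-9,13,17-trimethyloctadeca-8,12,16-trien-3-yn-5-ol (both carbinol epimers), via lithium acetylide 11 (not isolated)
Conditions: 5, n-BuLi (0.98 equiv), THF, −78 °C; then 10, −78 °C; AcOH, −78 °C
Reagents that add atoms: none
Why: 1,2-Addition of a lithium acetylide to a non-enolisable and strongly electrophilic α,α-dichloro aldehyde forms the C2–C3 bond, the configuration of the new carbinol is irrelevant since step 7 removes it, and the cold acid quench stops the chloro alkoxide from closing to a chloro epoxide.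

**Step 7**
Reactants: 12 propargylic alcohol
Product: 13 (2R,8E,12E)-1,2-bis(tert-butyldimethylsilyloxy)-6,6-dichloro-9,13,17-trimethyloctadeca-8,12,16-trien-3-yn-5-one
Conditions: Dess–Martin periodinane, CH2Cl2, 0 °C → rt
Reagents that add atoms: none
Why: Dess–Martin oxidation converts propargylic alcohols, electron-poor ones included, into ynones under neutral conditions that leave the silyl ethers, the CCl2 group and the trisubstituted alkenes untouched.

**Step 8**
Reactants: 13 dichloro ynone
Product: 15 (2S,3E,8E,12E)-1,2-bis(tert-butyldimethylsilyloxy)-6,6-dichloro-3-methoxy-9,13,17-trimethyloctadeca-3,8,12,16-tetraen-5-one, via (Z)-enol ether 14 (not isolated)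
Conditions: MeOH/CH2Cl2, DMAP (20 mol %), 0 °C → rt
Reagents that add atoms: methanol, CO
Why: Nucleophile-catalysed oxa-Michael addition of methanol to the ynone gives by anti addition first the Z enol ether 14, which equilibrates through reversible addition–elimination to the more stable E isomer 15 (methoxy oxygen turned away from the carbonyl, C6 and C3 on the same side), while the fully substituted CCl2 carbon offers neither an acidic hydrogen nor an SN2 site to catalyst or methanol.

**Step 9**
Reactants: 15 (E)-β-methoxy enone bis-TBS ether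
Product: 16 (2S,3E,8E,12E)-2-(tert-butyldimethylsilyloxy)-6,6-dichloro-1-hydroxy-3-methoxy-9,13,17-trimethyloctadeca-3,8,12,16-tetraen-5-one
Conditions: HF·pyridine, pyridine, THF, 0 °C
Reagents that add atoms: none
Why: Buffered HF·pyridine cleaves the unhindered primary TBS ether much faster than the secondary one flanked by the C1 enol ether, a standard steric differentiation of silyl ethers, and the weakly acidic medium excludes silyl migration.

**Step 10**
Reactants: 16 primary alcohol
Product: 17 (2R,3E,8E,12E)-2-(tert-butyldimethylsilyloxy)-6,6-dichloro-3-methoxy-9,13,17-trimethyl-5-oxooctadeca-3,8,12,16-tetraenal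
Conditions: Dess–Martin periodinane, CH2Cl2, 0 °C; pentane, filtration through a short pad of neutral silica; used at once
Reagents that add atoms: none
Why: Dess–Martin oxidation turns the primary alcohol into the aldehyde without any base, and C6 should hold its configuration over the short handling time because allylic 1,3-strain against the C3 acyl group keeps the C6–H bond close to the enone plane and thus badly aligned for enolisation.

**Step 11**
Reactants: 17 gem-dichloro keto aldehyde
Product: 20 yanuthone X2 6-O-TBS ether, via chloro enolate 18 (not isolated), via trans-chloro aldolate 19 (not isolated)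
Conditions: TDAE [tetrakis(dimethylamino)ethylene] (1.1 equiv), DMF (0.01 M), argon, −20 °C → rt
Reagents that add atoms: none
Why: Proposed new method: TDAE, a neutral organic two-electron donor, should take one chlorine out of the activated CCl2 ketone and so deliver the C4 α-chloro enolate 18 regiospecifically and without base, which is the point of the design because C6–H of 17 (α to the aldehyde, γ to the enone) would be removed by carbonate or amine bases before any C4–H and the only stereocentre that carries the absolute configuration would be lost. C4 of 18 then adds to the C5 aldehyde (6-(enolendo)-exo-trig, closes carbocycle A) and the C5 alkoxide of 19 expels the remaining chloride from C4 by rear-side attack (3-exo-tet, closes oxirane B), so that the sequence is a Darzens condensation whose enolate is made by reduction. The closest known reaction types are the TDAE-mediated union of benzylic gem-dihalides and aldehydes to oxiranes, the TDAE-generated enolates of chlorodifluoromethyl ketones that add to aldehydes, the metal-promoted dichloroacetate variant of the glycidic ester synthesis and the base-mediated intramolecular Darzens reaction; what is new is the use of an alkyl-substituted α,α-dichloro ketone in a ring-forming version. C5 is controlled by C6: in the half-chair transition state the OTBS group lies pseudo-equatorial and anti to the forming C4–C5 bond (polar Felkin–Anh arrangement), the alternative with pseudo-axial OTBS suffering a 1,3-diaxial contact with the C4 substituent, so the C5 oxygen ends pseudo-axial and cis to the C6 oxygen. C4 is controlled by the closure itself, since only the aldolate with oxygen and chlorine trans-diaxial can reach the necessarily cis-fused oxirane, while the metal-free aldolate of the other C4 configuration returns by retro-aldol and drains through 19. The step needs chemoselective reduction, secured by the much easier reduction of a gem-dichloro ketone compared with the monochloro ketone, epoxy ketone, aldehyde and vinylogous ester, and it needs cyclisation to outrun proton transfer and intermolecular aldol reaction, secured by the E C1=C2 geometry that places C4 beside C5 and by high dilution.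

**Step 12**
Reactants: 20 yanuthone X2 6-O-TBS ether
Product: 21 yanuthone X2
Conditions: HF·pyridine, THF, 0 °C → rt
Reagents that add atoms: none
Why: Fluoride-driven cleavage of the remaining secondary silyl ether under weakly acidic conditions spares the base-sensitive epoxy ketone, the vinylogous ester and the triene and touches no stereocentre.

**Compound list**
1 | methyl (S)-2,2-dimethyl-1,3-dioxolane-4-carboxylate | COC(=O)[C@@H]1COC(C)(C)O1 | starting material
2 | (S)-2,2-dimethyl-1,3-dioxolane-4-carbaldehyde | O=C[C@@H]1COC(C)(C)O1 | intermediate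
3 | (R)-4-ethynyl-2,2-dimethyl-1,3-dioxolane | C#C[C@@H]1COC(C)(C)O1 | intermediate
4 | (R)-but-3-yne-1,2-diol | C#C[C@@H](O)CO | intermediate
5 | (R)-3,4-bis(tert-butyldimethylsilyloxy)but-1-yne | C#C[C@@H](O[Si](C)(C)C(C)(C)C)CO[Si](C)(C)C(C)(C)C | intermediate
6 | methyl dichloroacetate | COC(=O)C(Cl)Cl | starting material
7 | (2E,6E)-farnesyl bromide | BrC/C=C(\C)CC/C=C(\C)CCC=C(C)C | starting material
8 | lithium enolate of methyl dichloroacetate | [Li+].COC([O-])=C(Cl)Cl | intermediate
9 | methyl (4E,8E)-2,2-dichloro-5,9,13-trimethyltetradeca-4,8,12-trienoate | COC(=O)C(Cl)(Cl)C/C=C(\C)CC/C=C(\C)CCC=C(C)C | intermediate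
10 | (4E,8E)-2,2-dichloro-5,9,13-trimethyltetradeca-4,8,12-trienal | O=CC(Cl)(Cl)C/C=C(\C)CC/C=C(\C)CCC=C(C)C | intermediate
11 | lithium acetylide of 5 | [Li]C#C[C@@H](O[Si](C)(C)C(C)(C)C)CO[Si](C)(C)C(C)(C)C | intermediate
12 | (2R,8E,12E)-1,2-bis(TBSO)-6,6-dichloro-9,13,17-trimethyloctadeca-8,12,16-trien-3-yn-5-ol, carbinol epimers | OC(C#C[C@@H](O[Si](C)(C)C(C)(C)C)CO[Si](C)(C)C(C)(C)C)C(Cl)(Cl)C/C=C(\C)CC/C=C(\C)CCC=C(C)C | intermediate
13 | (2R,8E,12E)-1,2-bis(TBSO)-6,6-dichloro-9,13,17-trimethyloctadeca-8,12,16-trien-3-yn-5-one | O=C(C#C[C@@H](O[Si](C)(C)C(C)(C)C)CO[Si](C)(C)C(C)(C)C)C(Cl)(Cl)C/C=C(\C)CC/C=C(\C)CCC=C(C)C | intermediate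
14 | (2S,3Z,8E,12E)-1,2-bis(TBSO)-6,6-dichloro-3-methoxy-9,13,17-trimethyloctadeca-3,8,12,16-tetraen-5-one | CC(C)(C)[Si](C)(C)OC[C@H](O[Si](C)(C)C(C)(C)C)/C(OC)=C/C(=O)C(Cl)(Cl)C/C=C(\C)CC/C=C(\C)CCC=C(C)C | intermediate
15 | (2S,3E,8E,12E)-1,2-bis(TBSO)-6,6-dichloro-3-methoxy-9,13,17-trimethyloctadeca-3,8,12,16-tetraen-5-one | CC(C)(C)[Si](C)(C)OC[C@H](O[Si](C)(C)C(C)(C)C)/C(OC)=C\C(=O)C(Cl)(Cl)C/C=C(\C)CC/C=C(\C)CCC=C(C)C | intermediate
16 | (2S,3E,8E,12E)-2-(TBSO)-6,6-dichloro-1-hydroxy-3-methoxy-9,13,17-trimethyloctadeca-3,8,12,16-tetraen-5-one | OC[C@H](O[Si](C)(C)C(C)(C)C)/C(OC)=C\C(=O)C(Cl)(Cl)C/C=C(\C)CC/C=C(\C)CCC=C(C)C | intermediate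
17 | (2R,3E,8E,12E)-2-(TBSO)-6,6-dichloro-3-methoxy-9,13,17-trimethyl-5-oxooctadeca-3,8,12,16-tetraenal (key-step precursor) | O=C[C@H](O[Si](C)(C)C(C)(C)C)/C(OC)=C\C(=O)C(Cl)(Cl)C/C=C(\C)CC/C=C(\C)CCC=C(C)C | intermediate
18 | C4 α-chloro enolate of the keto aldehyde (anion, TDAE-derived counter-ion, C3=C4 geometry open) | O=C[C@H](O[Si](C)(C)C(C)(C)C)/C(OC)=C\C([O-])=C(Cl)C/C=C(\C)CC/C=C(\C)CCC=C(C)C | intermediate
19 | ring-closed aldolate, C5 alkoxide trans to C4 chlorine and cis to C6 OTBS | COC1=CC(=O)[C@](Cl)(C/C=C(\C)CC/C=C(\C)CCC=C(C)C)[C@H]([O-])[C@@H]1O[Si](C)(C)C(C)(C)C | intermediate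
20 | yanuthone X2 6-O-TBS ether, (1R,5S,6R)-5-(TBSO)-4-methoxy-1-[(2E,6E)-farnesyl]-7-oxabicyclo[4.1.0]hept-3-en-2-one | COC1=CC(=O)[C@]2(C/C=C(\C)CC/C=C(\C)CCC=C(C)C)O[C@@H]2[C@@H]1O[Si](C)(C)C(C)(C)C | intermediate
21 | yanuthone X2, (1R,5S,6R)-5-hydroxy-4-methoxy-1-[(2E,6E)-farnesyl]-7-oxabicyclo[4.1.0]hept-3-en-2-one | COC1=CC(=O)[C@]2(C/C=C(\C)CC/C=C(\C)CCC=C(C)C)O[C@@H]2[C@@H]1O | target

**Step count**
- Total step count: 12.
- Longest linear sequence: 10 (steps 1–3 and 6–12). Steps 4 and 5 form the side branch.

**Steps most likely to fail**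

1. Step 11.
   - What may go wrong: electron transfer from TDAE to the CCl2 ketone may be slow. The free chloro enolate may exchange a proton with C6–H of unreacted aldehyde, which would erode the enantiopurity. Facial selectivity at C5 may be poor. The second C–Cl bond may be reduced before the oxirane closes.
   - Fallback (known chemistry), from 17 to 20: a chromium Reformatsky reaction (CrCl2 limited to two equivalents, catalytic LiI, THF, 0 °C) makes the chloro enolate as a non-basic chromium enolate, a species known to spare α-stereocentres of aldehydes. After aqueous work-up it should give the ring-closed trans-chlorohydrin F1 together with its C4 epimer F2.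
   - With the aldehyde gone, C6–H is no longer activated, so Cs2CO3 in MeCN can close F1 by ordinary halohydrin cyclisation. F2 re-enters through retro-aldol and aldol equilibration, and the route is rejoined at 20.

2. Step 8.
   - What may go wrong: the Z to E equilibration may be incomplete, or methanol may attack the activated C3 carbonyl with cleavage of a C–C bond.
   - Fallback, from 5 to 15: lithiation of 5 and trapping with methyl chloroformate gives methyl (R)-4,5-bis(TBSO)pent-2-ynoate F3. DMAP- or PMe3-catalysed addition of methanol to this alkynoate, the best documented substrate class for the reaction, gives methyl (S,E)-4,5-bis(TBSO)-3-methoxypent-2-enoate F4.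
   - Acylation of dichloromethyllithium (CH2Cl2, i-Pr2NLi, THF, −95 °C) by F4 gives the dichloromethyl ketone F5. Its lithium enolate [LiN(SiMe3)2, THF/DMPU, −78 °C] is alkylated with 7 as in step 4. The route is rejoined at 15, and steps 4 to 7 fall away.

3. Step 10.
   - What may go wrong: the hydroxy ketone may rest as a six-membered hemiketal on the activated C3 carbonyl, so that oxidation drags. C6 may enolise during the longer exposure and the two separate handling operations.
   - Fallback, from 4 to 17, in which the alcohol is never set free: selective silylation of 4 (TESCl, imidazole, CH2Cl2, −78 °C) gives (R)-1-(triethylsilyloxy)but-3-yn-2-ol F6. TBSOTf and 2,6-lutidine then give the mixed bis-silyl alkyne F7.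
   - The operations of steps 6 to 8 lead through the propargylic alcohol F8 and the ynone F9 to the (E)-β-methoxy enone F10. Direct oxidative desilylation of the primary TES ether under Swern conditions [(COCl)2, DMSO, CH2Cl2, −78 → −40 °C, then i-Pr2NEt, −78 °C, cold buffer quench] delivers the aldehyde in one operation. The route is rejoined at 17, and step 9 falls away.

**Further compounds**
F1 | step 11 | ring-closed chlorohydrin, C4 chlorine trans to C5 hydroxyl, C5 hydroxyl cis to C6 OTBS | COC1=CC(=O)[C@](Cl)(C/C=C(\C)CC/C=C(\C)CCC=C(C)C)[C@H](O)[C@@H]1O[Si](C)(C)C(C)(C)C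
F2 | step 11 | C4 epimer of F1, chlorine cis to C5 hydroxyl | COC1=CC(=O)[C@@](Cl)(C/C=C(\C)CC/C=C(\C)CCC=C(C)C)[C@H](O)[C@@H]1O[Si](C)(C)C(C)(C)C
F3 | step 8 | methyl (R)-4,5-bis(tert-butyldimethylsilyloxy)pent-2-ynoate | COC(=O)C#C[C@@H](O[Si](C)(C)C(C)(C)C)CO[Si](C)(C)C(C)(C)C
F4 | step 8 | methyl (S,E)-4,5-bis(tert-butyldimethylsilyloxy)-3-methoxypent-2-enoate | CC(C)(C)[Si](C)(C)OC[C@H](O[Si](C)(C)C(C)(C)C)/C(OC)=C\C(=O)OC
F5 | step 8 | (S,E)-5,6-bis(tert-butyldimethylsilyloxy)-1,1-dichloro-4-methoxyhex-3-en-2-one | CC(C)(C)[Si](C)(C)OC[C@H](O[Si](C)(C)C(C)(C)C)/C(OC)=C\C(=O)C(Cl)Cl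
F6 | step 10 | (R)-1-(triethylsilyloxy)but-3-yn-2-ol | C#C[C@@H](O)CO[Si](CC)(CC)CC
F7 | step 10 | (R)-3-(tert-butyldimethylsilyloxy)-4-(triethylsilyloxy)but-1-yne | C#C[C@@H](O[Si](C)(C)C(C)(C)C)CO[Si](CC)(CC)CC
F8 | step 10 | 1-O-TES analogue of 12 | OC(C#C[C@@H](O[Si](C)(C)C(C)(C)C)CO[Si](CC)(CC)CC)C(Cl)(Cl)C/C=C(\C)CC/C=C(\C)CCC=C(C)C
F9 | step 10 | 1-O-TES analogue of 13 | O=C(C#C[C@@H](O[Si](C)(C)C(C)(C)C)CO[Si](CC)(CC)CC)C(Cl)(Cl)C/C=C(\C)CC/C=C(\C)CCC=C(C)C
F10 | step 10 | 1-O-TES analogue of 15 | CC[Si](CC)(CC)OC[C@H](O[Si](C)(C)C(C)(C)C)/C(OC)=C\C(=O)C(Cl)(Cl)C/C=C(\C)CC/C=C(\C)CCC=C(C)C
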